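**Retrosynthetic overview**
1. Locants follow 1,2-dihydronaphthalene: C1 = CH bearing the pendant guaiacyl ring C, C2 = CH bearing CH2OAc, C3 = C–CHO, C4 = vinylic CH. Ring A is the benzo ring (C7 OH, C8 OMe) and ring B is C1–C4/C4a/C8a. The acetate goes on last, and its CH2OH comes from a C2 aldehyde.
2. The key disconnection is C1–C2 of ring B. An amine-catalysed, enantioconvergent 1,6-addition of the C2 enamine to a p-quinone methide, whose exocyclic carbon is C1, closes ring B and sets both stereocentres.
3. Enabling feature: the free OH of ring C stands para to the doubly benzylic C1, so loss of a leaving group from C1 dearomatises ring C to a quinone methide. C2 carries an oxygenated carbon that makes it an enamine α-carbon at the aldehyde level, and the (E)-C3=C4 bond on ring A holds C2 next to C1.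
4. C3=C4 comes from a cross-aldol condensation of the ring A aldehyde with succinaldehyde monoacetal. C1–C8a comes from ortho-lithiation of a vanillin acetal (between OMe and acetal) and addition to a second vanillin unit.
5. Ring order: rings A and C are bought (both from vanillin). Ring B is the only ring made, in step 8.

Key step: step 8

Remark: the target SMILES is read as the 1,2-trans (1S,2R) isomer; C1 of compounds 5–12 is deliberately racemic because step 8 erases that centre.

Step 1
Reactants: 1 vanillin (4-hydroxy-3-methoxybenzaldehyde)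
Product: 2 3-methoxy-4-(triisopropylsilyloxy)benzaldehyde
Conditions: i-Pr3SiCl, imidazole, DMF, rt
Reagents that add atoms: chlorotriisopropylsilane, CC(C)[Si](Cl)(C(C)C)C(C)C
Why: Imidazole-promoted silyl ether formation on a phenol; the bulky silyl group should survive n-BuLi and shield the neighbouring ring position in step 3.

Step 2
Reactants: 2 3-methoxy-4-(triisopropylsilyloxy)benzaldehyde
Product: 3 3-methoxy-4-(triisopropylsilyloxy)benzaldehyde dimethyl acetal
Conditions: HC(OMe)3, p-TsOH·H2O (cat.), MeOH, rt; Et3N quench
Reagents that add atoms: trimethyl orthoformate, COC(OC)OC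
Why: Acid-catalysed acetalisation masks the aldehyde and turns it into an ortho-directing group.

Step 3
Reactants: 3 3-methoxy-4-(triisopropylsilyloxy)benzaldehyde dimethyl acetal; 2 3-methoxy-4-(triisopropylsilyloxy)benzaldehyde
Product: 7 rac-3-methoxy-2-{methoxy[3-methoxy-4-(triisopropylsilyloxy)phenyl]methyl}-4-(triisopropylsilyloxy)benzaldehyde, via aryllithium 4 (not isolated), via lithium alkoxide 5 (not isolated), via methyl ether acetal 6 (not isolated)
Conditions: n-BuLi (1.1 equiv), THF, 0 °C; 2, −78 °C to 0 °C; MeI, DMPU, 0 °C to rt; then 0.5 M aq HCl, THF, 0 °C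
Reagents that add atoms: iodomethane, CI; water, O
Why: Directed ortho-metalation, in which acetal and methoxy group cooperate to place lithium on the ring carbon between them, followed by 1,2-addition to 2, Williamson-type O-methylation (which blocks later lactol and oxa-Michael ring formation) and hydrolysis of only the very labile aryl acetal; the new C1 centre is racemic and is erased in step 8.

Step 4
Reactants: 8 methyl 4,4-dimethoxybutanoate
Product: 9 4,4-dimethoxybutanal
Conditions: i-Bu2AlH (1.05 equiv), CH2Cl2, −78 °C; aq potassium sodium tartrate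
Reagents that add atoms: none
Why: Partial ester reduction, which stops at the tetrahedral aluminium hemiacetal at −78 °C and should release the aldehyde on work-up.

Step 5
Reactants: 7 rac-3-methoxy-2-{methoxy[3-methoxy-4-(triisopropylsilyloxy)phenyl]methyl}-4-(triisopropylsilyloxy)benzaldehyde; 9 4,4-dimethoxybutanal
Product: 10 rac-(E)-2-(2,2-dimethoxyethyl)-3-(ring A aryl of 7)prop-2-enal
Conditions: pyrrolidine (30 mol %), 4-(dimethylamino)benzoic acid (30 mol %), CH2Cl2, 40 °C, slow addition of 9
Reagents that add atoms: none
Why: Amine/acid-catalysed cross-aldol (Mannich-type) condensation, with the non-enolisable aryl aldehyde as acceptor and the enamine of 9 as donor; elimination should give the thermodynamic (E)-enal with ring A cis to the CH2 group (C2).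

Step 6
Reactants: 10 rac-(E)-2-(2,2-dimethoxyethyl)-3-(ring A aryl of 7)prop-2-enal
Product: 11 rac-(E)-2-(arylmethylidene)butanedial with both phenols silylated
Conditions: 1 M aq HCl, THF, 0 °C to rt
Reagents that add atoms: water, O
Why: Acid-catalysed acetal hydrolysis; while both phenols are silylated the benzhydryl methyl ether should ionise far more slowly than the aliphatic acetal, so C1 stays masked.

Step 7
Reactants: 11 rac-(E)-2-(arylmethylidene)butanedial with both phenols silylated
Product: 12 rac-(E)-2-(arylmethylidene)butanedial with both phenols free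
Conditions: n-Bu4NF (2.5 equiv), AcOH (2.5 equiv), THF, 0 °C; short silica plug, used at once
Reagents that add atoms: none
Why: Fluoride-mediated cleavage of aryl silyl ethers, buffered with AcOH to spare the enolisable dialdehyde and keep methoxide on C1.

Step 8
Reactants: 12 rac-(E)-2-(arylmethylidene)butanedial with both phenols free
Product: 15 (1S,2R)-7-hydroxy-1-(4-hydroxy-3-methoxyphenyl)-2-(hydroxymethyl)-8-methoxy-1,2-dihydronaphthalene-3-carbaldehyde, via enamine quinone methide 13 (not isolated), via cyclised dialdehyde 14 (not isolated)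
Conditions: (R)-α,α-diphenylprolinol trimethylsilyl ether (20 mol %), CF3CO2H (30 mol %), CHCl3, −20 °C to rt, Ar; then MeOH, −78 °C, NaBH4 (1.0 equiv); aq NH4Cl
Reagents that add atoms: none
Why: CF3CO2H, helped by the free para OH of ring C, expels methanol from C1 of 12 to give the p-quinone methide, the amine condenses with the unbranched saturated aldehyde to the (E)-enamine (13), the enamine α-carbon C2 adds in a 1,6 sense to the exocyclic quinone methide carbon C1, and rearomatisation of ring C plus iminium hydrolysis release 14 and the catalyst. The closest known reaction types are the enamine-catalysed asymmetric α-alkylation of aldehydes with p-quinone methides or with diarylcarbenium ions generated in situ from diarylmethanol derivatives, and the cyclisation of p-quinone methides onto tethered π-nucleophiles. Ring B closes in a 6-(enolexo)-exo-trig mode. C2 is set by the catalyst, whose CPh2(OSiMe3) group shields one face of the s-trans (E)-enamine so that the (R)-amine should give 2R, and C1 is set by the cyclic transition state, in which the quinone methide ring lies anti to the bulky enamine arm and pseudoaxial away from the C8 methoxy group, which should give the 1,2-trans (1S) centre; the racemic C1 centre of 12 is erased, so both enantiomers converge. The step needs enamine formation at only one aldehyde, secured by the α-branched push-pull enal being a poor partner for the hindered amine, and attack through C2 instead of C4 of the dienamine-like unit, secured by the (E)-C3=C4 bond, which lets only C2 reach C1 through a six-membered ring. NaBH4 at −78 °C should then reduce the saturated aldehyde of 14 faster than the enal deactivated by the para oxygen of ring A, which freezes the epimerisable C2 centre.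

Step 9
Reactants: 15 (1S,2R)-7-hydroxy-1-(4-hydroxy-3-methoxyphenyl)-2-(hydroxymethyl)-8-methoxy-1,2-dihydronaphthalene-3-carbaldehyde
Product: 16 (1S,2R)-2-(acetoxymethyl)-7-hydroxy-1-(4-hydroxy-3-methoxyphenyl)-8-methoxy-1,2-dihydronaphthalene-3-carbaldehyde (CNP0489020.1)
Conditions: AcOH (5 equiv), PPh3, diisopropyl azodicarboxylate, THF, 0 °C to rt
Reagents that add atoms: acetic acid, CC(=O)O
Why: Mitsunobu esterification, in which only the aliphatic primary alcohol is activated and the more acidic acetic acid, used in excess, should outcompete the phenols as nucleophile; substitution at the CH2 carbon leaves both stereocentres untouched.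

**Compound list**
1 | vanillin (4-hydroxy-3-methoxybenzaldehyde) | COc1cc(C=O)ccc1O | starting material
2 | 3-methoxy-4-(triisopropylsilyloxy)benzaldehyde | COc1cc(C=O)ccc1O[Si](C(C)C)(C(C)C)C(C)C | intermediate
3 | dimethyl acetal of 2 | COc1cc(C(OC)OC)ccc1O[Si](C(C)C)(C(C)C)C(C)C | intermediate
4 | aryllithium from 3 (Li between the acetal-bearing and the OMe-bearing ring carbons) | [Li]c1c(C(OC)OC)ccc(O[Si](C(C)C)(C(C)C)C(C)C)c1OC | intermediate
5 | racemic lithium benzhydryl alkoxide from 4 and 2 | [Li]OC(c1ccc(O[Si](C(C)C)(C(C)C)C(C)C)c(OC)c1)c1c(C(OC)OC)ccc(O[Si](C(C)C)(C(C)C)C(C)C)c1OC | intermediate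
6 | racemic benzhydryl methyl ether dimethyl acetal | COC(c1ccc(O[Si](C(C)C)(C(C)C)C(C)C)c(OC)c1)c1c(C(OC)OC)ccc(O[Si](C(C)C)(C(C)C)C(C)C)c1OC | intermediate
7 | racemic benzhydryl methyl ether aldehyde | COC(c1ccc(O[Si](C(C)C)(C(C)C)C(C)C)c(OC)c1)c1c(C=O)ccc(O[Si](C(C)C)(C(C)C)C(C)C)c1OC | intermediate
8 | methyl 4,4-dimethoxybutanoate | COC(=O)CCC(OC)OC | starting material
9 | 4,4-dimethoxybutanal | O=CCCC(OC)OC | intermediate
10 | racemic (E)-enal acetal, bis-silyl ether | O=C/C(CC(OC)OC)=C/c1ccc(O[Si](C(C)C)(C(C)C)C(C)C)c(OC)c1C(OC)c1ccc(O[Si](C(C)C)(C(C)C)C(C)C)c(OC)c1 | intermediate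
11 | racemic (E)-arylidene butanedial, bis-silyl ether | O=C/C(CC=O)=C/c1ccc(O[Si](C(C)C)(C(C)C)C(C)C)c(OC)c1C(OC)c1ccc(O[Si](C(C)C)(C(C)C)C(C)C)c(OC)c1 | intermediate
12 | racemic (E)-arylidene butanedial, free phenols | O=C/C(CC=O)=C/c1ccc(O)c(OC)c1C(OC)c1ccc(O)c(OC)c1 | intermediate
13 | (E)-enamine of the saturated aldehyde with the (R)-amine, ring C as p-quinone methide | C[Si](C)(C)OC([C@H]1CCCN1/C=C/C(C=O)=C\c1ccc(O)c(OC)c1C=C1C=CC(=O)C(OC)=C1)(c1ccccc1)c1ccccc1 | intermediate
14 | (1S,2R)-7-hydroxy-1-(4-hydroxy-3-methoxyphenyl)-8-methoxy-1,2-dihydronaphthalene-2,3-dicarbaldehyde | COc1cc([C@H]2c3c(ccc(O)c3OC)C=C(C=O)[C@@H]2C=O)ccc1O | intermediate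
15 | (1S,2R)-hydroxymethyl enal | COc1cc([C@H]2c3c(ccc(O)c3OC)C=C(C=O)[C@@H]2CO)ccc1O | intermediate
16 | CNP0489020.1, (1S,2R)-acetoxymethyl enal | COc1cc([C@H]2c3c(ccc(O)c3OC)C=C(C=O)[C@@H]2COC(C)=O)ccc1O | target

**Total step count:** 9. **Longest linear sequence:** 8 (steps 1, 2, 3, 5, 6, 7, 8, 9).

**Steps most likely to fail**

1. **Step 8.**
   - What may go wrong: poor facial selectivity at C1 during ring closure; epimerisation at C2 before the reduction; acid-driven Paal–Knorr-type cyclodehydration of the 1,4-dialdehyde unit; or uncatalysed closure through the enol, which would erode enantiomeric purity.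
   - Fallback (sets out from 7, comes back at 15): the same C1–C2 closure is run at the carboxylic acid level under auxiliary control. Trimethyl phosphonoacetate is alkylated (NaH, THF) with (R)-4-benzyl-3-(bromoacetyl)-1,3-oxazolidin-2-one to the phosphonate imide F1. Its Horner–Wadsworth–Emmons reaction with 7 (LiCl, i-Pr2NEt, MeCN) should give the (E)-arylidenesuccinate imide F2. TiCl4 (2.2 equiv) and i-Pr2NEt in CH2Cl2 at −78 °C form the chelated (Z)-titanium enolate and ionise the benzhydryl methyl ether. The SN1-type enolate alkylation, a known reaction of such enolates with stabilised carbenium ions, should then close ring B to the trans imide ester F3, with the benzyl group of the auxiliary blocking one enolate face. i-Bu2AlH reduces imide and ester to the diol F4, MnO2 oxidises only the allylic alcohol to the bis-silylated hydroxy enal F5, and n-Bu4NF/AcOH gives 15.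

2. **Step 5.**
   - What may go wrong: self-condensation of the aliphatic aldehyde outruns the cross reaction with the hindered, electron-rich aryl aldehyde; or double-bond geometry control is incomplete.
   - Fallback (sets out from 7, comes back at 10): the double bond is made by olefination at the ester level. Triethyl phosphonoacetate is alkylated (NaH, DMF) with bromoacetaldehyde dimethyl acetal to the phosphonate ester F6. Its Horner–Wadsworth–Emmons reaction with 7 (NaH, THF) should give the (E)-enoate F7. i-Bu2AlH gives the allylic alcohol F8, and MnO2 oxidises it to 10.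

3. **Step 7.**
   - What may go wrong: enolisation, double-bond migration or aldol oligomerisation of the 1,4-dialdehyde in the fluoride medium; or premature uncatalysed ring closure once the phenol of ring C is free.
   - Fallback (sets out from 10, comes back at 15): the order of unmasking is reversed, so the dialdehyde never meets fluoride and is never isolated. n-Bu4NF/AcOH is applied to the robust acetal 10 to give the bis-phenol acetal F9. The aldehyde is then released only in the flask of the ring closure, with the preformed CF3CO2H salt of the (R)-amine and H2O (10 equiv) in CHCl3. Enamine formation, quinone methide formation, ring closure and the NaBH4 quench follow as in step 8.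

**Further compounds**
F1 | step 8 | methyl 4-[(4R)-4-benzyl-2-oxo-1,3-oxazolidin-3-yl]-2-(dimethoxyphosphoryl)-4-oxobutanoate | COC(=O)C(CC(=O)N1[C@H](Cc2ccccc2)COC1=O)P(=O)(OC)OC
F2 | step 8 | (E)-arylidenesuccinate methyl ester (R)-4-benzyloxazolidinone imide, C1 racemic | COC(=O)/C(CC(=O)N1[C@H](Cc2ccccc2)COC1=O)=C/c1ccc(O[Si](C(C)C)(C(C)C)C(C)C)c(OC)c1C(OC)c1ccc(O[Si](C(C)C)(C(C)C)C(C)C)c(OC)c1
F3 | step 8 | (1S,2R)-trans dihydronaphthalene 3-methyl ester 2-imide, bis-silyl ether | COc1cc([C@H]2c3c(ccc(O[Si](C(C)C)(C(C)C)C(C)C)c3OC)C=C(C(=O)OC)[C@@H]2C(=O)N2[C@H](Cc3ccccc3)COC2=O)ccc1O[Si](C(C)C)(C(C)C)C(C)C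
F4 | step 8 | (1S,2R)-2,3-bis(hydroxymethyl) dihydronaphthalene, bis-silyl ether | COc1cc([C@H]2c3c(ccc(O[Si](C(C)C)(C(C)C)C(C)C)c3OC)C=C(CO)[C@@H]2CO)ccc1O[Si](C(C)C)(C(C)C)C(C)C
F5 | step 8 | (1S,2R)-hydroxymethyl enal, bis-silyl ether | COc1cc([C@H]2c3c(ccc(O[Si](C(C)C)(C(C)C)C(C)C)c3OC)C=C(C=O)[C@@H]2CO)ccc1O[Si](C(C)C)(C(C)C)C(C)C
F6 | step 5 | ethyl 2-(diethoxyphosphoryl)-4,4-dimethoxybutanoate | CCOC(=O)C(CC(OC)OC)P(=O)(OCC)OCC
F7 | step 5 | racemic ethyl (E)-2-(2,2-dimethoxyethyl)-3-arylprop-2-enoate, bis-silyl ether | CCOC(=O)/C(CC(OC)OC)=C/c1ccc(O[Si](C(C)C)(C(C)C)C(C)C)c(OC)c1C(OC)c1ccc(O[Si](C(C)C)(C(C)C)C(C)C)c(OC)c1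
F8 | step 5 | racemic (E)-allylic alcohol, bis-silyl ether | OC/C(CC(OC)OC)=C/c1ccc(O[Si](C(C)C)(C(C)C)C(C)C)c(OC)c1C(OC)c1ccc(O[Si](C(C)C)(C(C)C)C(C)C)c(OC)c1
F9 | step 7 | racemic (E)-enal acetal with both phenols free | O=C/C(CC(OC)OC)=C/c1ccc(O)c(OC)c1C(OC)c1ccc(O)c(OC)c1
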